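**Retrosynthetic overview**

1. Target 32 ⇐ alkene isomerisation of α‑methylene lactone 31 ⇐ intramolecular CrCl2 allylation of bromo enal 29 (C7–C8 bond; closes the ten‑membered ring and the lactone together).
2. 29 ⇐ ring A block 23, whose C10–H and C11=C12 come from a reductive 1,3‑transposition of the C12 carbonate 20 ⇐ 17.
3. 17 ⇐ epoxy cyclopentenol 15 by ring expansion: 1,2‑shift of the vinylic C10 from C14 to C1 (cyclopentene → cyclohexene) with in situ C2‑directed reduction at C14 by propanal. Enabling feature: in ring A (C1, C10–C14) the quaternary C1 lies between the ring carbinol C14 and the exocyclic acyloxy carbon C2, which are anti (a 2‑quaternary 1,3‑diol monoester), and C10 is the other ring neighbour of C1.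
4. 15 ⇐ 14 ⇐ vinyl iodide 13 (C1–C7, C15, C16; from nerol) + cyclopentenone 6 (C8–C14, C20; from allethrolone).
5. Ring order: cyclopentene (bought) → ring A by one‑carbon expansion (step 13) → ten‑membered ring and lactone (step 23).

Key step: step 13

Remark: briarane numbering is used (C1 quaternary carbon with C15 methyl; C2 propionyloxy carbon; C5(C16)=C6; C7 lactone carbinol; C8=C17(C19 methyl)–C18 lactone carbonyl; C9 methylene; C10 ring‑fusion CH; C11(C20)=C12; C14 acetoxy carbon); α means the face of ring A opposite to the C15 methyl.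

**Route**

Step 1
Reactants: 1 (RS)-allethrolone
Product: 2 (RS)-allethrolone acetate
Conditions: Ac2O, pyridine, DMAP (cat.), CH2Cl2, 0 °C
Reagents that add atoms: acetic anhydride, CC(=O)OC(C)=O
Why: DMAP‑catalysed acylation of the secondary allylic alcohol is fast at 0 °C, where the β‑acyloxy ketone should not eliminate, and the acetate is the substrate of the enzymatic resolution.

Step 2
Reactants: 2 (RS)-allethrolone acetate
Product: 3 (R)-allethrolone
Conditions: lipase from Burkholderia cepacia, phosphate buffer pH 7/MTBE, 30 °C, stopped at half conversion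
Reagents that add atoms: none
Why: Lipase‑catalysed enantioselective hydrolysis (kinetic resolution) of 4‑acyloxycyclopentenones should cleave the (R)‑acetate preferentially, so that the (R)‑alcohol is set free and the (S)‑acetate is left behind and separated; this fixes C12, from which all other stereocentres are derived.

Step 3
Reactants: 3 (R)-allethrolone
Product: 4 (R)-allethrolone TBS ether
Conditions: TBSCl, imidazole, DMF, 23 °C
Reagents that add atoms: tert‑butyldimethylsilyl chloride, CC(C)(C)[Si](C)(C)Cl
Why: Standard silylation of a secondary alcohol under mildly basic conditions gives an ether that survives organolithium, peroxide and Lewis acid steps and later shields one ring face.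

Step 4
Reactants: 4 (R)-allethrolone TBS ether
Product: 6 cyclopentenone dimethyl acetal, via aldehyde 5 (not isolated)
Conditions: O3, CH2Cl2, −78 °C (1 equiv, indicator end point); Me2S; then HC(OMe)3, PPTS, MeOH, 23 °C
Reagents that add atoms: ozone, [O-][O+]=O (the oxygen of aldehyde 5); trimethyl orthoformate, COC(OC)OC (the two methoxy groups of 6)
Why: Ozone attacks the electron‑rich terminal alkene far faster than the tetrasubstituted enone alkene, and acetalisation in the same flask masks the C8 aldehyde at the oxidation level needed later.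

Step 5
Reactants: 7 nerol
Product: 8 neryl 4‑methoxybenzyl ether
Conditions: NaH, PMBCl, Bu4NI (cat.), THF, 0 to 23 °C
Reagents that add atoms: 4‑methoxybenzyl chloride, COc1ccc(CCl)cc1
Why: Williamson etherification of the primary allylic alcohol proceeds without touching the (Z)‑alkene that later becomes C5=C6.

Step 6
Reactants: 8 neryl 4‑methoxybenzyl ether
Product: 9 6,7‑epoxyneryl 4‑methoxybenzyl ether
Conditions: mCPBA (1.0 equiv), NaHCO3, CH2Cl2, −20 °C
Reagents that add atoms: 3‑chloroperbenzoic acid, O=C(OO)c1cccc(Cl)c1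
Why: The remote trisubstituted alkene is more electron‑rich than the alkene deactivated by the allylic oxygen, so peracid epoxidation should be regioselective (the epoxide stereocentre is irrelevant).

Step 7
Reactants: 9 6,7‑epoxyneryl 4‑methoxybenzyl ether
Product: 10 (4Z)-6-(4‑methoxybenzyloxy)-4‑methylhex‑4‑enal
Conditions: H5IO6, THF/H2O, 0 °C
Reagents that add atoms: none
Why: Periodic acid opens the epoxide to the diol and cleaves it in one pot, which removes the isopropylidene carbons as acetone and leaves the C2 aldehyde with the (Z)‑alkene untouched.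

Step 8
Reactants: 10 (4Z)-6-(4‑methoxybenzyloxy)-4‑methylhex‑4‑enal
Product: 11 1,1‑dibromoalkene
Conditions: CBr4, PPh3, CH2Cl2, 0 °C
Reagents that add atoms: tetrabromomethane, BrC(Br)(Br)Br
Why: Corey–Fuchs dibromo‑olefination of an unhindered aldehyde adds the carbon that becomes C1.

Step 9
Reactants: 11 1,1‑dibromoalkene
Product: 12 (2Z)-3‑methyloct‑2‑en‑6‑yn‑1‑yl 4‑methoxybenzyl ether
Conditions: n‑BuLi (2.1 equiv), THF, −78 °C; then MeI, −78 to 23 °C
Reagents that add atoms: iodomethane, CI
Why: The second stage of the Corey–Fuchs reaction gives the lithium acetylide, which is methylated in the same flask to install C15.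

Step 10
Reactants: 12 (2Z)-3‑methyloct‑2‑en‑6‑yn‑1‑yl 4‑methoxybenzyl ether
Product: 13 (2Z,6E)-7‑iodo‑3‑methylocta‑2,6‑dien‑1‑yl 4‑methoxybenzyl ether
Conditions: Cp2Zr(H)Cl (excess), THF, 50 °C; then I2, 0 °C
Reagents that add atoms: iodine, II
Why: Syn‑hydrozirconation of a 2‑alkyne under equilibrating conditions places zirconium on the methyl‑bearing carbon, and iodinolysis with retention should give the (E)‑2‑iodoalkene, while the trisubstituted alkene and the ether are inert.

Step 11
Reactants: 13 (2Z,6E)-7‑iodo‑3‑methylocta‑2,6‑dien‑1‑yl 4‑methoxybenzyl ether; 6 cyclopentenone dimethyl acetal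
Product: 14 tertiary cyclopentenol
Conditions: 13, t‑BuLi (2 equiv), Et2O, −78 °C; CeCl3, THF, −78 °C; then 6
Reagents that add atoms: none
Why: Iodine–lithium exchange keeps the alkene geometry, and the organocerium reagent should add 1,2 to the enolisable enone on the face opposite to the C12 silyloxy group, which sets C14 with its hydroxyl cis to OTBS.

Step 12
Reactants: 14 tertiary cyclopentenol
Product: 15 epoxy cyclopentenol
Conditions: VO(acac)2 (cat.), t‑BuOOH, toluene, 0 °C
Reagents that add atoms: tert‑butyl hydroperoxide, CC(C)(C)OO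
Why: Hydroxyl‑directed vanadium‑catalysed epoxidation spares the remote C5=C6 alkene, and the tetrasubstituted ring alkene would have to be reached on the face carrying the cis C12 silyloxy group, so the exocyclic C1=C2 alkene should react; its face is chosen by allylic 1,2‑strain (C15 methyl over C13H2 and not over the substituted vinylic C10), which should give the trans‑epoxide shown and sets C1 and C2.

Step 13
Reactants: 15 epoxy cyclopentenol
Product: 17 ring A diol 2‑propionate, via hydroxy ketone 16 (not isolated)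
Conditions: SmI2 (0.3 equiv), EtCHO (5 equiv), ClCH2CH2Cl/THF, 23 °C
Reagents that add atoms: propanal, CCC=O
Why: Trivalent samarium formed in situ from SmI2 and propanal chelates the C14 hydroxyl and the epoxide oxygen of 15, the C1–O bond ionises and the vinylic ring carbon C10 shifts from C14 to C1 anti to the departing oxygen, so that the cyclopentene grows by one carbon into the cyclohexenone 16 (semipinacol rearrangement of a 2,3‑epoxy alcohol). The samarium alkoxide at C2 then adds to propanal and the hemiacetal passes its hydride to the C14 carbonyl through a chair‑like chelate (Evans–Tishchenko reduction), which gives the C2 propionate and the free C14 alcohol; the closest known reaction type is the samarium‑catalysed tandem semipinacol rearrangement/Tishchenko reduction of tertiary α‑hydroxy epoxides to 2‑quaternary anti‑1,3‑diol monoesters. Ring A is not closed by a cyclisation but by ring expansion: the six‑membered ring arises from the five‑membered one through the 1,2‑shift that makes the C1–C10 bond. The quaternary C1 is set by the epoxide configuration (inversion at C1, retention in the migrating carbon), C2 is carried over unchanged from the epoxide, and C14 is set anti to the C2 oxygen by the intramolecular hydride delivery. The step needs migration of C10 and not of C13, which the higher migratory aptitude of an alkenyl carbon and its antiperiplanar place in the chelate should secure, and it needs hydride transfer to outrun retro‑aldol cleavage, which the mild Lewis acid and the excess of aldehyde favour.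

Step 14
Reactants: 17 ring A diol 2‑propionate
Product: 18 C14 acetate
Conditions: Ac2O, DMAP, Et3N, CH2Cl2, 23 °C
Reagents that add atoms: acetic anhydride, CC(=O)OC(C)=O
Why: DMAP‑catalysed acetylation of the only free hydroxyl completes the differentiated C2 propionate/C14 acetate pair.

Step 15
Reactants: 18 C14 acetate
Product: 19 C12 allylic alcohol
Conditions: Bu4NF, AcOH, THF, 23 °C
Reagents that add atoms: none
Why: Buffered fluoride removes the secondary silyl ether without ester migration or cleavage of the acetal and the PMB ether.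

Step 16
Reactants: 19 C12 allylic alcohol
Product: 20 C12 methyl carbonate
Conditions: ClCO2Me, pyridine, DMAP (cat.), CH2Cl2, 0 °C
Reagents that add atoms: methyl chloroformate, COC(=O)Cl
Why: Acylation of the allylic alcohol gives the leaving group for ionisation by zerovalent palladium.

Step 17
Reactants: 20 C12 methyl carbonate
Product: 23 ring A acetal, via sulfonyl hydrazone 21 (not isolated), via allylic diazene 22 (not isolated)
Conditions: IPNBSH (N‑isopropylidene‑N'‑2‑nitrobenzenesulfonyl hydrazine), Pd(PPh3)4 (cat.), THF, 23 °C; then CF3CH2OH/H2O, AcOH, 23 °C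
Reagents that add atoms: none
Why: Tsuji–Trost substitution (ionisation with inversion, attack of the hydrazone nitrogen at the less hindered C12 with a second inversion) should put nitrogen on the α‑face with net retention, and hydrolysis, loss of sulfinic acid and suprafacial loss of N2 from the allylic diazene (reductive 1,3‑transposition) should deliver hydrogen to C10 on the α‑face and move the alkene to C11=C12.

Step 18
Reactants: 23 ring A acetal
Product: 24 C8 aldehyde
Conditions: LiBF4, MeCN/H2O, 23 °C
Reagents that add atoms: water, O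
Why: Mild Lewis acid hydrolysis of the dimethyl acetal should spare the two esters, the allylic PMB ether and the alkenes.

Step 19
Reactants: 24 C8 aldehyde; 25 methyl acrylate
Product: 26 Baylis–Hillman adduct
Conditions: DABCO, MeOH (cat.), neat methyl acrylate, 23 °C
Reagents that add atoms: none
Why: The Morita–Baylis–Hillman reaction of an unhindered aliphatic aldehyde attaches C17, C18 and C19 in one step; the C8 carbinol is formed as a mixture, which does not matter because C8 becomes sp2 in the next step.

Step 20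
Reactants: 26 Baylis–Hillman adduct
Product: 27 (Z)-2-(bromomethyl) enoate
Conditions: NBS, Me2S, CH2Cl2, 0 to 23 °C
Reagents that add atoms: N‑bromosuccinimide, O=C1CCC(=O)N1Br
Why: Activation of the allylic alcohol as an alkoxysulfonium salt and SN2' attack of bromide is the standard route from Baylis–Hillman alcohols to (Z)-2-(bromomethyl)alk‑2‑enoates.

Step 21
Reactants: 27 (Z)-2-(bromomethyl) enoate
Product: 28 C7 allylic alcohol
Conditions: DDQ, CH2Cl2/pH 7 buffer, 0 °C
Reagents that add atoms: none
Why: Oxidative cleavage of the PMB ether is compatible with the allylic bromide, the enoate and both esters.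

Step 22
Reactants: 28 C7 allylic alcohol
Product: 29 bromo (Z)-enal
Conditions: MnO2, CH2Cl2, 23 °C
Reagents that add atoms: none
Why: MnO2 oxidises only the allylic alcohol and should not isomerise the (Z)‑alkene.

Step 23
Reactants: 29 bromo (Z)-enal
Product: 31 α‑methylene lactone, via hydroxy ester 30 (not isolated)
Conditions: CrCl2 (excess), THF, 23 °C, slow addition at high dilution; then p‑TsOH (cat.), CH2Cl2
Reagents that add atoms: none
Why: In this intramolecular Barbier‑type (Nozaki–Hiyama) allylation the allylchromium species formed from the bromide adds through its γ‑carbon C8 to the enal carbon C7 in a closed chair‑like transition state, which closes the ten‑membered ring as known for germacranolide‑type rings, and the C7 hydroxyl then lactonises; C7 is set by the macrocyclic transition state, which is expected to expose the enal face leading to the 7S configuration, and C8 is erased in step 24.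

Step 24
Reactants: 31 α‑methylene lactone
Product: 32 CNP0112230.2 (target)
Conditions: RhCl3·3H2O (cat.), EtOH, 70 °C
Reagents that add atoms: none
Why: Rhodium hydride addition–elimination should move the exocyclic alkene into conjugated, tetrasubstituted position C8=C17 (the thermodynamic butenolide) under neutral conditions that should not epimerise C7.

**Compound list**

1 | (RS)-allethrolone, 4‑hydroxy‑3‑methyl‑2‑(prop‑2‑en‑1‑yl)cyclopent‑2‑en‑1‑one (racemic) | C=CCC1=C(C)C(O)CC1=O | starting material
2 | (RS)-allethrolone acetate, 2‑methyl‑4‑oxo‑3‑(prop‑2‑en‑1‑yl)cyclopent‑2‑en‑1‑yl acetate (racemic) | C=CCC1=C(C)C(OC(C)=O)CC1=O | intermediate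
3 | (R)-allethrolone, (4R)-4‑hydroxy‑3‑methyl‑2‑(prop‑2‑en‑1‑yl)cyclopent‑2‑en‑1‑one | C=CCC1=C(C)[C@H](O)CC1=O | intermediate
4 | (4R)-4‑(tert‑butyldimethylsilyloxy)-3‑methyl‑2‑(prop‑2‑en‑1‑yl)cyclopent‑2‑en‑1‑one | C=CCC1=C(C)[C@H](O[Si](C)(C)C(C)(C)C)CC1=O | intermediate
5 | 2‑[(3R)-3‑(tert‑butyldimethylsilyloxy)-2‑methyl‑5‑oxocyclopent‑1‑en‑1‑yl]acetaldehyde | O=CCC1=C(C)[C@H](O[Si](C)(C)C(C)(C)C)CC1=O | intermediate
6 | (4R)-4‑(tert‑butyldimethylsilyloxy)-2‑(2,2‑dimethoxyethyl)-3‑methylcyclopent‑2‑en‑1‑one | COC(OC)CC1=C(C)[C@H](O[Si](C)(C)C(C)(C)C)CC1=O | intermediate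
7 | nerol, (2Z)-3,7‑dimethylocta‑2,6‑dien‑1‑ol | CC(C)=CCC/C(C)=C\CO | starting material
8 | neryl 4‑methoxybenzyl ether | CC(C)=CCC/C(C)=C\COCc1ccc(OC)cc1 | intermediate
9 | 6,7‑epoxyneryl 4‑methoxybenzyl ether (racemic at the epoxide) | CC1(C)OC1CC/C(C)=C\COCc1ccc(OC)cc1 | intermediate
10 | (4Z)-6‑(4‑methoxybenzyloxy)-4‑methylhex‑4‑enal | O=CCC/C(C)=C\COCc1ccc(OC)cc1 | intermediate
11 | (2Z)-7,7‑dibromo‑3‑methylhepta‑2,6‑dien‑1‑yl 4‑methoxybenzyl ether | BrC(Br)=CCC/C(C)=C\COCc1ccc(OC)cc1 | intermediate
12 | (2Z)-3‑methyloct‑2‑en‑6‑yn‑1‑yl 4‑methoxybenzyl ether | CC#CCC/C(C)=C\COCc1ccc(OC)cc1 | intermediate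
13 | (2Z,6E)-7‑iodo‑3‑methylocta‑2,6‑dien‑1‑yl 4‑methoxybenzyl ether | C/C(I)=C\CC/C(C)=C\COCc1ccc(OC)cc1 | intermediate
14 | (1R,4R)-4‑(tert‑butyldimethylsilyloxy)-2‑(2,2‑dimethoxyethyl)-1‑[(2E,6Z)-8‑(4‑methoxybenzyloxy)-6‑methylocta‑2,6‑dien‑2‑yl]-3‑methylcyclopent‑2‑en‑1‑ol (hydroxyl cis to OTBS) | COC(OC)CC1=C(C)[C@H](O[Si](C)(C)C(C)(C)C)C[C@@]1(O)/C(C)=C/CC/C(C)=C\COCc1ccc(OC)cc1 | intermediate
15 | C1–C2 trans‑epoxide of 14 (C1 R, C2 S in briarane numbering) | COC(OC)CC1=C(C)[C@H](O[Si](C)(C)C(C)(C)C)C[C@@]1(O)[C@]2(C)O[C@H]2CC/C(C)=C\COCc1ccc(OC)cc1 | intermediate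
16 | ring‑expanded β‑hydroxy ketone: cyclohex‑3‑en‑1‑one (C14 ketone) with quaternary C1 (C15 methyl β, C2 carbinol chain α), C10=C11, C12 α‑OTBS, C9–C8 dimethyl acetal chain | O[C@@H](CC/C(C)=C\COCc1ccc(OC)cc1)[C@@]1(C)C(=O)C[C@@H](O[Si](C)(C)C(C)(C)C)C(C)=C1CC(OC)OC | intermediate
17 | anti‑1,3‑diol monoester of 16: C2 propionate, C14 α‑hydroxyl | CCC(=O)O[C@@H](CC/C(C)=C\COCc1ccc(OC)cc1)[C@@]1(C)[C@@H](O)C[C@@H](O[Si](C)(C)C(C)(C)C)C(C)=C1CC(OC)OC | intermediate
18 | C14 α‑acetate of 17 | CCC(=O)O[C@@H](CC/C(C)=C\COCc1ccc(OC)cc1)[C@@]1(C)[C@@H](OC(C)=O)C[C@@H](O[Si](C)(C)C(C)(C)C)C(C)=C1CC(OC)OC | intermediate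
19 | C12 α‑allylic alcohol (silyl ether of 18 removed) | CCC(=O)O[C@@H](CC/C(C)=C\COCc1ccc(OC)cc1)[C@@]1(C)[C@@H](OC(C)=O)C[C@@H](O)C(C)=C1CC(OC)OC | intermediate
20 | C12 α‑methyl carbonate of 19 | CCC(=O)O[C@@H](CC/C(C)=C\COCc1ccc(OC)cc1)[C@@]1(C)[C@@H](OC(C)=O)C[C@@H](OC(=O)OC)C(C)=C1CC(OC)OC | intermediate
21 | C12 α‑N‑(2‑nitrobenzenesulfonyl)‑N'‑isopropylidene hydrazine adduct | CCC(=O)O[C@@H](CC/C(C)=C\COCc1ccc(OC)cc1)[C@@]1(C)[C@@H](OC(C)=O)C[C@@H](N(N=C(C)C)S(=O)(=O)c2ccccc2[N+](=O)[O-])C(C)=C1CC(OC)OC | intermediate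
22 | C12 α‑allylic diazene | CCC(=O)O[C@@H](CC/C(C)=C\COCc1ccc(OC)cc1)[C@@]1(C)[C@@H](OC(C)=O)C[C@@H](N=N)C(C)=C1CC(OC)OC | intermediate
23 | ring A block: cyclohex‑11‑ene with C1 (C15 β, C2 propionate chain α), C10 (H α, C9–C8 dimethyl acetal chain β), C14 α‑acetate | CCC(=O)O[C@@H](CC/C(C)=C\COCc1ccc(OC)cc1)[C@@]1(C)[C@@H](OC(C)=O)CC=C(C)[C@@H]1CC(OC)OC | intermediate
24 | C8 aldehyde from 23 | CCC(=O)O[C@@H](CC/C(C)=C\COCc1ccc(OC)cc1)[C@@]1(C)[C@@H](OC(C)=O)CC=C(C)[C@@H]1CC=O | intermediate
25 | methyl acrylate | C=CC(=O)OC | starting material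
26 | Baylis–Hillman adduct (C8 carbinol as a mixture of epimers) | CCC(=O)O[C@@H](CC/C(C)=C\COCc1ccc(OC)cc1)[C@@]1(C)[C@@H](OC(C)=O)CC=C(C)[C@@H]1CC(O)C(=C)C(=O)OC | intermediate
27 | methyl (Z)-2‑(bromomethyl)alk‑2‑enoate (C8=C17, C9 cis to CH2Br) | CCC(=O)O[C@@H](CC/C(C)=C\COCc1ccc(OC)cc1)[C@@]1(C)[C@@H](OC(C)=O)CC=C(C)[C@@H]1C/C=C(\CBr)C(=O)OC | intermediate
28 | C7 allylic alcohol (PMB removed) | CCC(=O)O[C@@H](CC/C(C)=C\CO)[C@@]1(C)[C@@H](OC(C)=O)CC=C(C)[C@@H]1C/C=C(\CBr)C(=O)OC | intermediate
29 | bromo (Z)-enal (C7 aldehyde) | CCC(=O)O[C@@H](CC/C(C)=C\C=O)[C@@]1(C)[C@@H](OC(C)=O)CC=C(C)[C@@H]1C/C=C(\CBr)C(=O)OC | intermediate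
30 | macrocyclic C7 hydroxy ester (C8 configuration not specified, erased later) | CCC(=O)O[C@H]1CC/C(C)=C\[C@H](O)C(C(=C)C(=O)OC)C[C@H]2C(C)=CC[C@H](OC(C)=O)[C@]12C | intermediate
31 | 17(19)-methylene lactone (C8 configuration not specified, erased later) | CCC(=O)O[C@H]1CC/C(C)=C\[C@@H]2OC(=O)C(=C)C2C[C@H]2C(C)=CC[C@H](OC(C)=O)[C@]12C | intermediate
32 | CNP0112230.2: (1S,2S,5Z,7S,10S,14S)-14‑acetoxy‑2‑propanoyloxybriara‑5,8(17),11‑trien‑18,7‑olide | CCC(=O)O[C@H]1CC/C(C)=C\[C@@H]2OC(=O)C(C)=C2C[C@H]2C(C)=CC[C@H](OC(C)=O)[C@]12C | target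

**Step count**

Total step count: 24. Longest linear sequence: 20 steps (steps 5–10, then 11–24, from nerol).

**Steps most likely to fail**

1. Step 13 (key step). Retro‑aldol cleavage of the β‑hydroxy ketone at the quaternary C1, or acyl migration between the two oxygens, may compete with the hydride transfer. The anti selectivity may also erode if the hemiacetal chelate is disfavoured next to the quaternary centre. Fallback: rearrangement and reduction are separated and the ester is made before the carbinol. Setting out from 15, ZnBr2 in CH2Cl2 should give the isolated hydroxy ketone 16. Acylation with propionic anhydride and DMAP gives the C2 propionate ketone F1. Reduction with NaBH4 in MeOH at −40 °C, with hydride expected from the ring face opposite to the branched C2 substituent on C1, comes back to the route at 17.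

2. Step 17. Ionisation of the hindered, 2‑methyl‑substituted cyclic carbonate may be slow, the allylpalladium species may lose a β‑hydrogen to give a diene, or the nucleophile may attack the wrong terminus. Fallback: nitrogen is introduced by SN2 displacement and not through an allyl complex. Setting out from 19, Mitsunobu inversion with chloroacetic acid (PPh3, DIAD) gives the C12 β‑chloroacetate F2. Thiourea and NaHCO3 in EtOH remove only the chloroacetyl group and give the C12 β‑alcohol F3. A second Mitsunobu reaction with 2‑nitrobenzenesulfonyl hydrazide (PPh3, DEAD, THF, −30 °C, then 23 °C) inverts C12 again to the α‑sulfonyl hydrazine F4. F4 loses sulfinic acid to the diazene 22, and loss of N2 comes back to the route at 23.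

3. Step 23. Intermolecular coupling (oligomerisation) may outrun ring closure, and the enal may be attacked on the wrong face, which would give the C7 epimer. Fallback: the allyl metal is made as a stable reagent first, and the ring is closed by an acid‑catalysed allylboration, whose facial selectivity can be steered by a chiral phosphoric acid. Setting out from 27, palladium‑catalysed borylation (Pd2(dba)3, bis(pinacolato)diboron, toluene, 50 °C) gives the allylboronate PMB ether F5. DDQ gives the allylboronate alcohol F6 and MnO2 the allylboronate enal F7. Sc(OTf)3 or a chiral phosphoric acid at high dilution closes the ring through hydroxy ester 30, and lactonisation comes back to the route at 31.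

**Further compounds**

F1 | step 13 | C2 propionate of hydroxy ketone 16 (C14 ketone) | CCC(=O)O[C@@H](CC/C(C)=C\COCc1ccc(OC)cc1)[C@@]1(C)C(=O)C[C@@H](O[Si](C)(C)C(C)(C)C)C(C)=C1CC(OC)OC
F2 | step 17 | C12 β‑chloroacetate (C12 epimer series of 19) | CCC(=O)O[C@@H](CC/C(C)=C\COCc1ccc(OC)cc1)[C@@]1(C)[C@@H](OC(C)=O)C[C@H](OC(=O)CCl)C(C)=C1CC(OC)OC
F3 | step 17 | C12 β‑alcohol (C12 epimer of 19) | CCC(=O)O[C@@H](CC/C(C)=C\COCc1ccc(OC)cc1)[C@@]1(C)[C@@H](OC(C)=O)C[C@H](O)C(C)=C1CC(OC)OC
F4 | step 17 | C12 α‑N‑(2‑nitrobenzenesulfonyl) hydrazine | CCC(=O)O[C@@H](CC/C(C)=C\COCc1ccc(OC)cc1)[C@@]1(C)[C@@H](OC(C)=O)C[C@@H](N(N)S(=O)(=O)c2ccccc2[N+](=O)[O-])C(C)=C1CC(OC)OC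
F5 | step 23 | allylboronate PMB ether (pinacol boronate in place of bromide in 27) | CCC(=O)O[C@@H](CC/C(C)=C\COCc1ccc(OC)cc1)[C@@]1(C)[C@@H](OC(C)=O)CC=C(C)[C@@H]1C/C=C(\CB2OC(C)(C)C(C)(C)O2)C(=O)OC
F6 | step 23 | allylboronate C7 alcohol | CCC(=O)O[C@@H](CC/C(C)=C\CO)[C@@]1(C)[C@@H](OC(C)=O)CC=C(C)[C@@H]1C/C=C(\CB2OC(C)(C)C(C)(C)O2)C(=O)OC
F7 | step 23 | allylboronate (Z)-enal | CCC(=O)O[C@@H](CC/C(C)=C\C=O)[C@@]1(C)[C@@H](OC(C)=O)CC=C(C)[C@@H]1C/C=C(\CB2OC(C)(C)C(C)(C)O2)C(=O)OC
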